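**Retrosynthetic overview**
1. No ring is built. The chromone (noreugenin 1) and the piperidine (1-methylpiperidin-4-one 2) are bought intact. The only C–C disconnection is C8–C4′, made by Friedel–Crafts hydroxyalkylation/dehydration (carbinol 3, then the achiral o-hydroxystyrene 4).
2. C3′–O comes from dihydroxylation of 4 (racemic diol 5). The angelate is installed before the stereocentres exist, from angelic anhydride 6 (diester 7, then hydroxy ester 8).
3. C4′–H and both stereocentres come last. 8 ionises to o-quinone methide 9, which equilibrates with the achiral enol ester 10, and a chiral phosphoric acid/Hantzsch ester transfer hydrogenation gives the target 11.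

Assumption: noreugenin, angelic anhydride, TRIP and the Hantzsch ester are taken as commercially available.
Handling note: 4 is an MPTP-type 4-aryl-1-methyl-1,2,3,6-tetrahydropyridine and is treated as a potential neurotoxin.

**Step 1**
Reactants: 1 noreugenin (5,7-dihydroxy-2-methyl-4H-chromen-4-one); 2 1-methylpiperidin-4-one
Product: 4 5,7-dihydroxy-2-methyl-8-(1-methyl-1,2,3,6-tetrahydropyridin-4-yl)-4H-chromen-4-one, via carbinol 3 (not isolated)
Conditions: AcOH, HCl (g), 95 °C; aq NaHCO3
Reagents that add atoms: none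
Why: Friedel–Crafts hydroxyalkylation of the phloroglucinol-type ring by the protonated ketone followed by E1 dehydration of carbinol 3; C8 is the less hindered nucleophilic site of a 5,7-dihydroxychromone (the site taken in Mannich reactions), the addition is reversible so the C8 isomer should accumulate, and no stereocentre is formed.

**Step 2**
Reactants: 4 5,7-dihydroxy-2-methyl-8-(1-methyl-1,2,3,6-tetrahydropyridin-4-yl)-4H-chromen-4-one
Product: 5 rac-8-[(3R,4R)-3,4-dihydroxy-1-methylpiperidin-4-yl]-5,7-dihydroxy-2-methyl-4H-chromen-4-one (cis-diol; racemate)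
Conditions: OsO4 (2 mol%), NMO (1.5 equiv), acetone/H2O 4:1, rt; aq Na2SO3
Reagents that add atoms: N-methylmorpholine N-oxide, C[N+]1([O-])CCOCC1; water, O
Why: Upjohn syn-dihydroxylation, in which OsO4 takes the electron-rich trisubstituted styrenyl C=C far faster than the electron-poor pyrone C=C and NMO leaves the amine and phenols alone; the diol is racemic on purpose because both centres are erased and reset in step 4.

**Step 3**
Reactants: 5 rac-cis-diol; 6 angelic anhydride [(2Z)-2-methylbut-2-enoic anhydride]
Product: 8 rac-(3R,4R)-4-(5,7-dihydroxy-2-methyl-4-oxo-4H-chromen-8-yl)-4-hydroxy-1-methylpiperidin-3-yl (2Z)-2-methylbut-2-enoate, via bis-angelate 7 (not isolated)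
Conditions: LiN(SiMe3)2 (3.2 equiv), THF, −20 °C; 6 (2.4 equiv), −20 to 0 °C; MeOH, 0 °C, 30 min; aq NH4Cl
Reagents that add atoms: none
Why: Acylation of lithium alkoxide/phenoxide by the anhydride is stereoconservative for angelates (no acylpyridinium, so no Z to E drift) and gives the 3′,7-diester because the tertiary 4′-O and the chelated 5-O are unreactive; the 7-aryl ester of this vinylogous acid is an active ester that methoxide/MeOH cleaves in minutes while the hindered secondary angelate stays.

**Step 4**
Reactants: 8 rac-hydroxy angelate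
Product: 11 (3S,4R)-4-(5,7-dihydroxy-2-methyl-4-oxo-4H-chromen-8-yl)-1-methylpiperidin-3-yl (2Z)-2-methylbut-2-enoate (target), via o-quinone methide 9 (not isolated), via enol angelate 10 (not isolated)
Conditions: Tf2NH (1.0 equiv), TRIP [3,3′-bis(2,4,6-triisopropylphenyl)-1,1′-binaphthyl-2,2′-diyl hydrogen phosphate, 10 mol%, enantiomer that gives the (3S,4R) product], Hantzsch ester (diethyl 2,6-dimethyl-1,4-dihydropyridine-3,5-dicarboxylate, 1.5 equiv), 5 Å MS, CHCl3, 35 °C; aq NaHCO3
Reagents that add atoms: none
Why: Proposed new method: the chiral phosphoric acid ionises the o-hydroxybenzylic alcohol of 8 to o-quinone methide 9, which loses and regains C3′–H through the achiral enol ester 10 so that the racemic C3′ centre is scrambled, and the acid-bound 9 takes hydride at C4′ from the Hantzsch ester anti to the pseudoaxial 3′-acyloxy group (allylic 1,3-strain and acyloxy participation both point this way), which gives the cis ester while the catalyst selects one of the two interconverting enantiomers of 9, i.e. a dynamic kinetic asymmetric transfer hydrogenation that sets C3′ (S) and C4′ (R) together and cannot touch the angelate C=C; the closest known reaction type is the chiral phosphoric acid/Hantzsch ester transfer hydrogenation of o-quinone methides generated from o-hydroxybenzyl alcohols or o-hydroxystyrenes (one stereocentre, no α-oxygen, no dynamic resolution), and the amine is held as its triflimide salt so that it does not quench the catalyst.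

**Compound list**
1 | noreugenin (5,7-dihydroxy-2-methyl-4H-chromen-4-one) | Cc1cc(=O)c2c(O)cc(O)cc2o1 | starting material
2 | 1-methylpiperidin-4-one | CN1CCC(=O)CC1 | starting material
3 | 5,7-dihydroxy-8-(4-hydroxy-1-methylpiperidin-4-yl)-2-methyl-4H-chromen-4-one (carbinol, not isolated) | CN1CCC(O)(CC1)c1c(O)cc(O)c2c(=O)cc(C)oc12 | intermediate
4 | 5,7-dihydroxy-2-methyl-8-(1-methyl-1,2,3,6-tetrahydropyridin-4-yl)-4H-chromen-4-one | CN1CCC(=CC1)c1c(O)cc(O)c2c(=O)cc(C)oc12 | intermediate
5 | rac-8-[(3R,4R)-3,4-dihydroxy-1-methylpiperidin-4-yl]-5,7-dihydroxy-2-methyl-4H-chromen-4-one (cis-diol; racemate, one enantiomer drawn) | O[C@@H]1CN(C)CC[C@@]1(O)c1c(O)cc(O)c2c(=O)cc(C)oc12 | intermediate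
6 | angelic anhydride [(2Z)-2-methylbut-2-enoic anhydride] | C/C=C(/C)C(=O)OC(=O)/C(C)=C\C | starting material
7 | rac-(3R,4R)-3′,7-bis-angelate of 5 (not isolated; racemate, one enantiomer drawn) | C/C=C(/C)C(=O)O[C@@H]1CN(C)CC[C@@]1(O)c1c(OC(=O)/C(C)=C\C)cc(O)c2c(=O)cc(C)oc12 | intermediate
8 | rac-(3R,4R)-4-(5,7-dihydroxy-2-methyl-4-oxo-4H-chromen-8-yl)-4-hydroxy-1-methylpiperidin-3-yl (2Z)-2-methylbut-2-enoate (racemate, one enantiomer drawn) | C/C=C(/C)C(=O)O[C@@H]1CN(C)CC[C@@]1(O)c1c(O)cc(O)c2c(=O)cc(C)oc12 | intermediate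
9 | 4-(5-hydroxy-2-methyl-4,7-dioxo-4H-chromen-8(7H)-ylidene)-1-methylpiperidin-3-yl (2Z)-2-methylbut-2-enoate (o-quinone methide, not isolated; C3′ dynamic, either C=C geometry) | C/C=C(/C)C(=O)OC1CN(C)CCC1=C3C(=O)C=C(O)C2=C3OC(C)=CC2=O | intermediate
10 | 4-(5,7-dihydroxy-2-methyl-4-oxo-4H-chromen-8-yl)-1-methyl-1,2,5,6-tetrahydropyridin-3-yl (2Z)-2-methylbut-2-enoate (enol angelate, achiral, not isolated) | C/C=C(/C)C(=O)OC1=C(CCN(C)C1)c1c(O)cc(O)c2c(=O)cc(C)oc12 | intermediate
11 | (3S,4R)-4-(5,7-dihydroxy-2-methyl-4-oxo-4H-chromen-8-yl)-1-methylpiperidin-3-yl (2Z)-2-methylbut-2-enoate (CNP0241711.2) | C/C=C(/C)C(=O)O[C@@H]1CN(C)CC[C@@H]1c1c(O)cc(O)c2c(=O)cc(C)oc12 | target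

**Step count and risks**
Total steps: 4. Longest linear sequence: 4 (1 → 4 → 5 → 8 → 11).

The three steps most likely to fail, in order, are 4, 1 and 3.

Step 4 is the new reaction. The open points are these:
- C3′ scrambling through 10 may be slower than hydride transfer, which would erode ee.
- TRIP may be too weak to ionise a carbinol that carries a β-acyloxy group and a nearby ammonium.
- The absolute sense given by TRIP has to be checked on the first run against the standards made below; whichever catalyst enantiomer delivers 11 is used.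

The first adjustments are pre-equilibrating 8 to 10 before adding the Hantzsch ester, and switching to a more acidic N-triflyl phosphoramide. The fallback uses known chemistry and sets out from 8. Ionic hydrogenation of the tertiary o-hydroxybenzylic alcohol with Et3SiH/CF3CO2H in CH2Cl2 at −20 to 0 °C, with hydride again entering anti to the 3′-acyloxy group, gives the racemic cis ester F1. Preparative SFC on an amylose carbamate chiral stationary phase separates it into 11 and its (3R,4S) enantiomer F2. The fallback comes back to the route at 11.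

Step 1 may give the C6 regioisomer or oligomers from the o-hydroxystyrene in hot acid. The fallback replaces the Friedel–Crafts union by a cross-coupling with fixed regiochemistry and sets out from 1.
- Me2SO4/K2CO3 in refluxing acetone gives 5,7-dimethoxy-2-methyl-4H-chromen-4-one F3.
- NIS/CF3CO2H in MeCN iodinates the dialkoxychromone at C8 to give 8-iodo-5,7-dimethoxy-2-methyl-4H-chromen-4-one F4.
- Suzuki–Miyaura coupling with commercial 1-methyl-1,2,3,6-tetrahydropyridine-4-boronic acid pinacol ester (Pd(dppf)Cl2, K3PO4, dioxane/H2O, 90 °C) gives the dimethyl ether of the alkene, 5,7-dimethoxy-2-methyl-8-(1-methyl-1,2,3,6-tetrahydropyridin-4-yl)-4H-chromen-4-one F5.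
- Pyridine hydrochloride at 180 °C removes both methyl groups.

The fallback comes back to the route at 4.

Step 3 may suffer from 3′ to 4′ acyl migration through the tertiary alkoxide, incomplete discrimination of the oxygens, or Z to E drift. The fallback is a protecting-group route without alkoxides and sets out from 5.
- tBuMe2SiCl (1.05 equiv)/Et3N in CH2Cl2–DMF at 0 °C silylates the acidic 7-phenol to give the 7-O-silyl diol F6.
- The mixed anhydride from angelic acid and 2,4,6-trichlorobenzoyl chloride (Et3N, toluene, 75 °C) acylates the secondary 3′-OH thermally to give the 7-O-silyl 3′-angelate F7.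
- Bu4NF/AcOH in THF at 0 °C removes the silyl group.

The fallback comes back to the route at 8.

**Further compounds**
F1 | step 4 | racemic cis ester (1:1 mixture of 11 and F2) | C/C=C(/C)C(=O)O[C@@H]1CN(C)CC[C@@H]1c1c(O)cc(O)c2c(=O)cc(C)oc12.C/C=C(/C)C(=O)O[C@H]1CN(C)CC[C@H]1c1c(O)cc(O)c2c(=O)cc(C)oc12
F2 | step 4 | (3R,4S)-4-(5,7-dihydroxy-2-methyl-4-oxo-4H-chromen-8-yl)-1-methylpiperidin-3-yl (2Z)-2-methylbut-2-enoate (enantiomer of 11) | C/C=C(/C)C(=O)O[C@H]1CN(C)CC[C@H]1c1c(O)cc(O)c2c(=O)cc(C)oc12
F3 | step 1 | 5,7-dimethoxy-2-methyl-4H-chromen-4-one | Cc1cc(=O)c2c(OC)cc(OC)cc2o1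
F4 | step 1 | 8-iodo-5,7-dimethoxy-2-methyl-4H-chromen-4-one | Cc1cc(=O)c2c(OC)cc(OC)c(I)c2o1
F5 | step 1 | 5,7-dimethoxy-2-methyl-8-(1-methyl-1,2,3,6-tetrahydropyridin-4-yl)-4H-chromen-4-one | CN1CCC(=CC1)c1c(OC)cc(OC)c2c(=O)cc(C)oc12
F6 | step 3 | rac-7-[(tert-butyldimethylsilyl)oxy]-8-[(3R,4R)-3,4-dihydroxy-1-methylpiperidin-4-yl]-5-hydroxy-2-methyl-4H-chromen-4-one (racemate, one enantiomer drawn) | O[C@@H]1CN(C)CC[C@@]1(O)c1c(O[Si](C)(C)C(C)(C)C)cc(O)c2c(=O)cc(C)oc12
F7 | step 3 | rac-(3R,4R)-4-{7-[(tert-butyldimethylsilyl)oxy]-5-hydroxy-2-methyl-4-oxo-4H-chromen-8-yl}-4-hydroxy-1-methylpiperidin-3-yl (2Z)-2-methylbut-2-enoate (racemate, one enantiomer drawn) | C/C=C(/C)C(=O)O[C@@H]1CN(C)CC[C@@]1(O)c1c(O[Si](C)(C)C(C)(C)C)cc(O)c2c(=O)cc(C)oc12
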